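No constants were to hand for your flasks, so I had no rate law to integrate and reckoned from the earlier runs instead. You wanted a quick number and guessed that summer, left longer, would hold the purer product; I expected the opposite.

| flask | left-handed substrate | right-handed substrate | gas | free catalyst | remark | time |
|---|---|---|---|---|---|---|
| south-east | 59 mM | 59 mM | 8.4 mM (held) | 4.2 mM | run made earlier |  |
| north-east | 92 mM | 92 mM | 8.4 mM (held) | 4.2 mM | run made earlier |  |
| south-west | 42 mM | 42 mM | 8.4 mM (held) | 8.4 mM | run made earlier |  |
| summer | 42 mM | 42 mM | 8.4 mM (held) | 4.2 mM |  | 15 min |
| autumn | 42 mM | 42 mM | 8.4 mM (held) | 4.2 mM |  | 5.0 min |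

| run | time / min | left-handed product / % | right-handed product / % |
|---|---|---|---|
| south-east | 1.33 | 0.6 | 0.5 |
| south-east | 2.50 | 3.4 | 0.8 |
| south-east | 4.00 | 6.0 | 0.8 |
| south-east | 5.00 | 8.0 | 2.6 |
| south-east | 6.00 | 7.9 | 3.0 |
| south-east | 8.00 | 11.9 | 4.7 |
| south-east | 10.0 | 14.6 | 5.4 |
| north-east | 1.33 | 0.9 | 0 |
| north-east | 2.50 | 2.8 | 0 |
| north-east | 4.00 | 3.7 | 1.9 |
| north-east | 5.00 | 5.7 | 1.0 |
| north-east | 6.00 | 7.2 | 2.6 |
| north-east | 8.00 | 9.0 | 3.0 |
| north-east | 10.0 | 10.5 | 3.6 |
| south-west | 0.833 | 1.8 | 0 |
| south-west | 2.50 | 4.1 | 2.3 |
| south-west | 4.00 | 8.7 | 3.3 |
| south-west | 6.00 | 13.2 | 4.4 |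
| south-west | 10.0 | 21.6 | 8.0 |

(standard deviation of a reading: 0.5 percentage points)

* the winner by excess of left-handed product over right-handed product in the product; "neither" if no more than 2 percentage points parts them (summer / autumn / neither)
* excess of left-handed product over right-handed product in the product at the end, summer
* excess of left-handed product over right-handed product in the product at the end, autumn

- free catalyst is single-handed; left-handed substrate and right-handed substrate are mirror images of each other, charged as a racemate, each of them at the stated concentration
- what was read earlier has a scatter of 0.5 percentage points, one standard deviation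
- at the start none of the gas is in solution
- an excess is the difference of the two amounts in percent of their sum
- an excess is below zero if the other one leads

I worked with the fraction left, not the fraction made. If one catalyst takes both substrates at rates proportional to their own amounts, the logarithms of their fractions left keep a fixed ratio. Each substrate was half of the charge, so the fraction left is one minus 2 times the reading. The last readings gave 3.02 in south-east, 3.15 in north-east and 3.24 in south-west, with a mean of 3.14. This s, the logarithm of the left-handed fraction left over that of the right-handed, is the usual selectivity factor. If x of the right-handed substrate is left, then x to the power s of the left-handed substrate is left, and the excess follows.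

Right-handed product had grown by 0.657 mM min⁻¹ on average in the earlier runs. Taken as steady, that put x at 92.2% for autumn and 76.5% for summer, so the excess came to 48.5% for autumn and 41.5% for summer. Autumn stood 7 percentage points ahead, more than the margin.

The forecast said autumn, with 44% for summer and 50% for autumn, above my figures, expecting “about 2 mM/min, slowing gently”.

The flasks gave autumn: 43.8% for summer and 50.1% for autumn. Summer still held 80% of its right-handed substrate, more than my 76.5%.

    2 free catalyst → spent catalyst A (k = 1.51 M⁻¹ min⁻¹)
    gas ⇌ partner, rate k2*(csat - [partner]) (kL = 0.414 min⁻¹)
    partner + free catalyst → spent catalyst B (k = 1.81 M⁻¹ min⁻¹)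
    partner + free catalyst + right-handed substrate → free catalyst + right-handed product (k = 1380 M⁻² min⁻¹)
    partner + free catalyst + left-handed substrate → free catalyst + left-handed product (k = 4430 M⁻² min⁻¹)

In summer the left-handed step used partner 2.6 times as fast as the right-handed step at 6.81 min, but 2.0 times as fast at 15.0 min. At the end, s times the ratio of the fractions left, 49% over 80%, gives 1.92, against that 2.0.

The summer flask read at 40.0 min had 50% of its right-handed substrate left, so s gave 11.1% of the left-handed substrate and an excess of 27.7%. It held 11% and showed 28.0%.

(The readings are simulated for an exercise; noise was put on by code.)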